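**Retrosynthetic overview**
1. Cut the depside ester C(=O)–OAr bond to give acid 7 (A ring) and phenol 5 (B ring), joined last by carbodiimide esterification at the only non-chelated OH.
2. Both halves come from one intermediate, formyl ester 3: CHO → CH3 gives 5, and methyl ester cleavage gives 7.
3. Formyl ester 3 comes from formylation of commercial atraric acid 1 at its only free ring position.
4. No ring is formed (both benzene rings are carried through from 1), and no protecting groups are used.

Assumption: the target has no stereocentre or other stereogenic element, so "single enantiomer" needs no stereocontrol; methyl 2,4-dihydroxy-3,6-dimethylbenzoate (atraric acid) is taken as commercially available.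

**Route**

Step 1
Reactants: 1 methyl 2,4-dihydroxy-3,6-dimethylbenzoate (atraric acid)
Product: 3 methyl 5-formyl-2,4-dihydroxy-3,6-dimethylbenzoate, via chloro(methoxy)methyl arene 2 (not isolated)
Conditions: Cl2CHOMe (1.5 eq), TiCl4 (3 eq), CH2Cl2, 0 °C → rt; then ice/1 M HCl
Reagents that add atoms: dichloromethyl methyl ether, COC(Cl)Cl (formyl carbon); water, O (formyl oxygen, on hydrolytic work-up)
Why: Rieche formylation (electrophilic aromatic substitution) at C5, the only unsubstituted ring carbon, which is ortho/para to the two hydroxyls; the α-chloro ether is hydrolysed to the aldehyde on work-up, and no stereocentre remains.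

Step 2 (uses about half of 3)
Reactants: 3 methyl 5-formyl-2,4-dihydroxy-3,6-dimethylbenzoate
Product: 5 methyl 2,4-dihydroxy-3,5,6-trimethylbenzoate, via benzylic alcohol 4 (not isolated)
Conditions: H2 (1 atm), 10% Pd/C, AcOH, cat. HClO4, rt
Reagents that add atoms: none
Why: catalytic hydrogenation of the aryl aldehyde followed by acid-assisted benzylic hydrogenolysis of the o/p-hydroxybenzyl alcohol gives the methyl group; the methyl ester, phenols and arene are inert under these conditions.

Step 3 (uses the other half of 3)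
Reactants: 3 methyl 5-formyl-2,4-dihydroxy-3,6-dimethylbenzoate
Product: 7 5-formyl-2,4-dihydroxy-3,6-dimethylbenzoic acid, via acylium hydrogensulfate 6 (not isolated)
Conditions: conc. H2SO4, 0 °C → rt, 45 min; then pour onto ice, cold work-up, use directly
Reagents that add atoms: water, O (carboxyl OH oxygen, on quench)
Why: Newman-type AAc1 hydrolysis, in which the di-ortho-substituted, o/p-hydroxy-stabilised benzoate ionises to the acylium ion and water captures it on quench; the ring is fully substituted so it cannot be sulfonated, and cold acid avoids the decarboxylation that hot alkali causes.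

Step 4
Reactants: 7 5-formyl-2,4-dihydroxy-3,6-dimethylbenzoic acid; 5 methyl 2,4-dihydroxy-3,5,6-trimethylbenzoate
Product: 9 isopseudocyphellarin A (methyl 4-[(5-formyl-2,4-dihydroxy-3,6-dimethylbenzoyl)oxy]-2-hydroxy-3,5,6-trimethylbenzoate), via O-acylisourea 8 (not isolated)
Conditions: DCC (1.1 eq), dry Et2O–toluene, rt, 48 h
Reagents that add atoms: none
Why: carbodiimide (DMAP-free Steglich-type) esterification; the 4-OH of 5 is the only hydroxyl not hydrogen-bonded to a carbonyl (2-OH of 5 is chelated to its ester, both OH of 7 to C=O/CHO), so it alone attacks the activated acid; no stereocentre is formed.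

**Compound list**
1 | methyl 2,4-dihydroxy-3,6-dimethylbenzoate (atraric acid) | COC(=O)c1c(C)cc(O)c(C)c1O | starting material
2 | methyl 5-[chloro(methoxy)methyl]-2,4-dihydroxy-3,6-dimethylbenzoate (racemic, titanium-bound, not isolated) | COC(=O)c1c(C)c(C(Cl)OC)c(O)c(C)c1O | intermediate
3 | methyl 5-formyl-2,4-dihydroxy-3,6-dimethylbenzoate | COC(=O)c1c(C)c(C=O)c(O)c(C)c1O | intermediate
4 | methyl 2,4-dihydroxy-5-(hydroxymethyl)-3,6-dimethylbenzoate (not isolated) | COC(=O)c1c(C)c(CO)c(O)c(C)c1O | intermediate
5 | methyl 2,4-dihydroxy-3,5,6-trimethylbenzoate | COC(=O)c1c(C)c(C)c(O)c(C)c1O | intermediate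
6 | 5-formyl-2,4-dihydroxy-3,6-dimethylbenzoylium hydrogensulfate (not isolated) | Cc1c(C#[O+])c(O)c(C)c(O)c1C=O.OS(=O)(=O)[O-] | intermediate
7 | 5-formyl-2,4-dihydroxy-3,6-dimethylbenzoic acid | OC(=O)c1c(C)c(C=O)c(O)c(C)c1O | intermediate
8 | O-(5-formyl-2,4-dihydroxy-3,6-dimethylbenzoyl)-N,N'-dicyclohexylisourea (not isolated) | Cc1c(C(=O)OC(=NC2CCCCC2)NC2CCCCC2)c(O)c(C)c(O)c1C=O | intermediate
9 | isopseudocyphellarin A (achiral) | COC(=O)c1c(C)c(C)c(OC(=O)c2c(C)c(C=O)c(O)c(C)c2O)c(C)c1O | target

**Step count and risks**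
Total steps: 4. Longest linear sequence: 3 (1 → 3 → 5 → 9, or 1 → 3 → 7 → 9).

Most likely to fail, step 4 (depside coupling). Both partners are hindered and the acid carries free phenols and an aldehyde, so N-acylurea formation or self-condensation of 7 may dominate. The fallback sets out from 1 (with 5 as the unchanged coupling partner) and comes back at 9; it removes the formyl group and the free 4-OH from the acid partner and formylates last. Compound 1 is benzylated selectively at its non-chelated 4-OH (BnBr, K2CO3, acetone, reflux) to methyl 4-(benzyloxy)-2-hydroxy-3,6-dimethylbenzoate F1. Saponification (KOH, aq. DMSO, 90 °C, then cold HCl) gives 4-(benzyloxy)-2-hydroxy-3,6-dimethylbenzoic acid F2. Trifluoroacetic anhydride-mediated condensation of F2 with 5 (toluene, rt, mixed-anhydride acylation) gives methyl 4-{[4-(benzyloxy)-2-hydroxy-3,6-dimethylbenzoyl]oxy}-2-hydroxy-3,5,6-trimethylbenzoate F3. Hydrogenolysis (H2, Pd/C, EtOAc) gives methyl 4-[(2,4-dihydroxy-3,6-dimethylbenzoyl)oxy]-2-hydroxy-3,5,6-trimethylbenzoate F4. F4 has only one aromatic C–H in the whole molecule, so Rieche formylation (Cl2CHOMe, TiCl4, CH2Cl2, 0 °C, then aq. HCl) can only deliver 9.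

Second, step 3 (ester cleavage in conc. H2SO4). The protonated formyl group may slow acylium formation, and the β-resorcylic acid may decarboxylate or deformylate. The fallback sets out from 1 and comes back at 7; it replaces the methyl ester by a hydrogenolysable benzyl ester. Compound 1, which lacks the formyl group, is cleaved with cold conc. H2SO4 to 2,4-dihydroxy-3,6-dimethylbenzoic acid F5, which can also be bought. Carboxylate-selective alkylation (BnBr, KHCO3, DMF, rt) gives benzyl 2,4-dihydroxy-3,6-dimethylbenzoate F6. Rieche formylation as in step 1 gives benzyl 5-formyl-2,4-dihydroxy-3,6-dimethylbenzoate F7. Neutral hydrogenolysis (H2 1 atm, Pd/C, EtOAc, stopped after 1 equiv.) then releases 7 without aqueous acid or base and before the chelated aldehyde is touched.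

Third, step 2 (CHO → CH3 hydrogenolysis). It may stall at alcohol 4 or be sluggish on this vinylogous-acid aldehyde. The fallback sets out from 3 and comes back at 5; it replaces catalytic hydrogenolysis by thioacetal desulfurisation. Compound 3 is converted with ethane-1,2-dithiol and BF3·OEt2 (CH2Cl2, rt) into methyl 5-(1,3-dithiolan-2-yl)-2,4-dihydroxy-3,6-dimethylbenzoate F8, and Raney nickel (EtOH, reflux, Mozingo reduction) gives 5.

**Further compounds**
F1 | step 4 | methyl 4-(benzyloxy)-2-hydroxy-3,6-dimethylbenzoate | COC(=O)c1c(C)cc(OCc2ccccc2)c(C)c1O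
F2 | step 4 | 4-(benzyloxy)-2-hydroxy-3,6-dimethylbenzoic acid | OC(=O)c1c(C)cc(OCc2ccccc2)c(C)c1O
F3 | step 4 | methyl 4-{[4-(benzyloxy)-2-hydroxy-3,6-dimethylbenzoyl]oxy}-2-hydroxy-3,5,6-trimethylbenzoate | COC(=O)c1c(C)c(C)c(OC(=O)c2c(C)cc(OCc3ccccc3)c(C)c2O)c(C)c1O
F4 | step 4 | methyl 4-[(2,4-dihydroxy-3,6-dimethylbenzoyl)oxy]-2-hydroxy-3,5,6-trimethylbenzoate | COC(=O)c1c(C)c(C)c(OC(=O)c2c(C)cc(O)c(C)c2O)c(C)c1O
F5 | step 3 | 2,4-dihydroxy-3,6-dimethylbenzoic acid | OC(=O)c1c(C)cc(O)c(C)c1O
F6 | step 3 | benzyl 2,4-dihydroxy-3,6-dimethylbenzoate | O=C(OCc1ccccc1)c1c(C)cc(O)c(C)c1O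
F7 | step 3 | benzyl 5-formyl-2,4-dihydroxy-3,6-dimethylbenzoate | O=C(OCc1ccccc1)c1c(C)c(C=O)c(O)c(C)c1O
F8 | step 2 | methyl 5-(1,3-dithiolan-2-yl)-2,4-dihydroxy-3,6-dimethylbenzoate | COC(=O)c1c(C)c(C2SCCS2)c(O)c(C)c1O
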